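**Retrosynthetic overview**
1. Target 25 ⇐ double desilylation of 24 ⇐ Horner–Wadsworth–Emmons union (C15=C15') of trienynal 15 with the C7 allylic phosphonate 22.
2. 15 ⇐ ester 13 ⇐ key vinylogous Mukaiyama aldol (C11–C12 bond) of the ring-bearing enynal 7 with silyl dienolate 10 of methyl 3-methylbut-2-enoate, then dehydration.
3. 7 ⇐ Sonogashira coupling of enol triflate 4 with (2E)-3-methylpent-2-en-4-yn-1-ol 5; 4 ⇐ (4R,6R)-actinol 1, which supplies the only stereocentre.
4. 22 ⇐ pent-4-yn-1-ol 16 by Zr-catalysed methylalumination with formaldehyde trapping (fixes the 13'E alkene), bromination, Arbuzov reaction.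
5. Ring order: there is one ring only; it is not built but carried intact from 1.

Assumption: 1 and 5 are bought as the single isomers shown; TBS = tert-butyldimethylsilyl, TBSO = tert-butyldimethylsilyloxy; comments use carotenoid numbering (C7 = alkyne carbon on the ring, on to C15, then C15' down to C10' = CH2OH).

**Step 1**
Reactants: 1 (4R,6R)-4-hydroxy-2,2,6-trimethylcyclohexan-1-one (actinol)
Product: 2 (4R,6R)-4-(TBSO)-2,2,6-trimethylcyclohexan-1-one
Conditions: TBSCl, imidazole, DMF, rt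
Reagents that add atoms: tert-butyldimethylsilyl chloride (TBSCl), CC(C)(C)[Si](C)(C)Cl
Why: Standard silyl ether formation on the secondary alcohol; the carbinol stereocentre (the future ring C–OH, R) is not touched.

**Step 2**
Reactants: 2 (4R,6R)-4-(TBSO)-2,2,6-trimethylcyclohexan-1-one
Product: 4 (4R)-4-(TBSO)-2,6,6-trimethylcyclohex-1-en-1-yl trifluoromethanesulfonate, via lithium enolate 3 (not isolated)
Conditions: LiN(iPr)2, THF, −78 → 0 °C; then PhNTf2, −78 °C → rt
Reagents that add atoms: N-phenylbis(trifluoromethanesulfonimide) (PhNTf2), O=S(=O)(N(c1ccccc1)S(=O)(=O)C(F)(F)F)C(F)(F)F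
Why: Regiospecific enolate O-triflation, since C6 carries the only α-hydrogen; the C6 stereocentre is erased on purpose and the silyloxy-bearing centre stays R.

**Step 3**
Reactants: 4 (4R)-4-(TBSO)-2,6,6-trimethylcyclohex-1-en-1-yl trifluoromethanesulfonate; 5 (2E)-3-methylpent-2-en-4-yn-1-ol
Product: 6 (2E)-5-[(4R)-4-(TBSO)-2,6,6-trimethylcyclohex-1-en-1-yl]-3-methylpent-2-en-4-yn-1-ol
Conditions: Pd(PPh3)4 (5 mol %), CuI (10 mol %), iPr2NH, DMF, 50 °C, degassed
Reagents that add atoms: none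
Why: Sonogashira coupling (oxidative addition of the enol triflate to zerovalent palladium, copper acetylide transmetalation) forms C6–C7; the 9E alkene of 5 is not involved and is carried through.

**Step 4**
Reactants: 6 (2E)-5-[(4R)-4-(TBSO)-2,6,6-trimethylcyclohex-1-en-1-yl]-3-methylpent-2-en-4-yn-1-ol
Product: 7 (2E)-5-[(4R)-4-(TBSO)-2,6,6-trimethylcyclohex-1-en-1-yl]-3-methylpent-2-en-4-ynal
Conditions: MnO2 (activated, excess), CH2Cl2, rt, dark
Reagents that add atoms: none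
Why: Chemoselective MnO2 oxidation of the primary allylic alcohol under neutral conditions keeps the 9E geometry and the silyl ether.

**Step 5**
Reactants: 8 methyl 3-methylbut-2-enoate
Product: 10 tert-butyl[(1-methoxy-3-methylbuta-1,3-dien-1-yl)oxy]dimethylsilane, via lithium dienolate 9 (not isolated)
Conditions: LiN(iPr)2, THF/DMPU, −78 °C; then TBSCl, −78 °C → rt
Reagents that add atoms: tert-butyldimethylsilyl chloride (TBSCl), CC(C)(C)[Si](C)(C)Cl
Why: γ-Deprotonation of the β,β-disubstituted enoate gives the extended enolate, which is O-silylated to the silyl dienolate (ketene acetal geometry is irrelevant).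

**Step 6**
Reactants: 7 (2E)-5-[(4R)-4-(TBSO)-2,6,6-trimethylcyclohex-1-en-1-yl]-3-methylpent-2-en-4-ynal; 10 tert-butyl[(1-methoxy-3-methylbuta-1,3-dien-1-yl)oxy]dimethylsilane
Product: 11 methyl (2E,6E)-5-hydroxy-3,7-dimethyl-9-[(4R)-4-(TBSO)-2,6,6-trimethylcyclohex-1-en-1-yl]nona-2,6-dien-8-ynoate (C5 epimers)
Conditions: BF3·OEt2 (1.2 equiv), CH2Cl2/Et2O 9:1, −78 °C; aq. NaHCO3
Reagents that add atoms: none
Why: Vinylogous Mukaiyama aldol addition: the terminal (γ) carbon of the silyl dienolate attacks the BF3-activated aldehyde in an open transition state (1,2-addition, the enal β-carbon being disubstituted) to form C11–C12; the new C13=C14 bond is E because the dienolate reacts s-trans, and the C11 carbinol (about 1:1) is removed in step 7.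

**Step 7**
Reactants: 11 methyl (2E,6E)-5-hydroxy-3,7-dimethyl-9-[(4R)-4-(TBSO)-2,6,6-trimethylcyclohex-1-en-1-yl]nona-2,6-dien-8-ynoate
Product: 13 methyl (2E,4E,6E)-3,7-dimethyl-9-[(4R)-4-(TBSO)-2,6,6-trimethylcyclohex-1-en-1-yl]nona-2,4,6-trien-8-ynoate, via allylic mesylate 12 (not isolated)
Conditions: MsCl, Et3N, CH2Cl2, −20 °C; then DBU, −20 °C → rt
Reagents that add atoms: none
Why: Mesylation and DBU-induced vinylogous E1cB elimination complete the aldol condensation; 11E is strongly preferred because an 11Z bond would clash with the C13 methyl, and the 9E and 13E bonds are not touched.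

**Step 8**
Reactants: 13 methyl (2E,4E,6E)-3,7-dimethyl-9-[(4R)-4-(TBSO)-2,6,6-trimethylcyclohex-1-en-1-yl]nona-2,4,6-trien-8-ynoate
Product: 14 (2E,4E,6E)-3,7-dimethyl-9-[(4R)-4-(TBSO)-2,6,6-trimethylcyclohex-1-en-1-yl]nona-2,4,6-trien-8-yn-1-ol
Conditions: iBu2AlH (2.5 equiv), CH2Cl2, −78 °C; aq. potassium sodium tartrate (KNaC4H4O6)
Reagents that add atoms: none
Why: 1,2-Reduction of the conjugated ester by the aluminium hydride at low temperature gives the allylic alcohol without touching the alkyne, the alkenes or the silyl ether.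

**Step 9**
Reactants: 14 (2E,4E,6E)-3,7-dimethyl-9-[(4R)-4-(TBSO)-2,6,6-trimethylcyclohex-1-en-1-yl]nona-2,4,6-trien-8-yn-1-ol
Product: 15 (2E,4E,6E)-3,7-dimethyl-9-[(4R)-4-(TBSO)-2,6,6-trimethylcyclohex-1-en-1-yl]nona-2,4,6-trien-8-ynal
Conditions: MnO2 (activated, excess), CH2Cl2, rt, dark
Reagents that add atoms: none
Why: Neutral MnO2 oxidation of the polyenylic alcohol to the aldehyde, the standard retinol-to-retinal type step, with no geometric isomerisation.

**Step 10**
Reactants: 16 pent-4-yn-1-ol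
Product: 17 tert-butyldimethyl(pent-4-yn-1-yloxy)silane
Conditions: TBSCl, imidazole, DMF, rt
Reagents that add atoms: tert-butyldimethylsilyl chloride (TBSCl), CC(C)(C)[Si](C)(C)Cl
Why: Silyl ether protection of the primary alcohol so that it tolerates the organoaluminium chemistry and falls off together with the ring silyl ether at the end.

**Step 11**
Reactants: 17 tert-butyldimethyl(pent-4-yn-1-yloxy)silane
Product: 20 (2E)-6-(TBSO)-3-methylhex-2-en-1-ol, via alkenylalane 18 (not isolated), via lithium aluminate 19 (not isolated)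
Conditions: Me3Al (2.5 equiv), Cp2ZrCl2 (0.25 equiv), CH2Cl2, 0 °C → rt; strip volatiles, hexane; n-BuLi, THF, −78 → 0 °C; (CH2O)n, rt; aq. NH4Cl
Reagents that add atoms: trimethylaluminium (Me3Al), C[Al](C)C; paraformaldehyde as formaldehyde, C=O
Why: Negishi zirconium-catalysed methylalumination adds Me and Al syn across the terminal alkyne (Al on the terminal carbon), fixing the 13'E trisubstituted alkene; the alkenylaluminate then adds to formaldehyde with retention.

**Step 12**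
Reactants: 20 (2E)-6-(TBSO)-3-methylhex-2-en-1-ol
Product: 21 tert-butyl{[(4E)-6-bromo-4-methylhex-4-en-1-yl]oxy}dimethylsilane
Conditions: CBr4, PPh3, CH2Cl2, 0 °C
Reagents that add atoms: carbon tetrabromide, BrC(Br)(Br)Br
Why: Appel bromination converts the primary allylic alcohol to the primary allylic bromide under neutral conditions with the E alkene and silyl ether intact.

**Step 13**
Reactants: 21 tert-butyl{[(4E)-6-bromo-4-methylhex-4-en-1-yl]oxy}dimethylsilane
Product: 22 diethyl [(2E)-6-(TBSO)-3-methylhex-2-en-1-yl]phosphonate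
Conditions: P(OEt)3 (neat), 120 °C
Reagents that add atoms: triethyl phosphite, CCOP(OCC)OCC
Why: Michaelis–Arbuzov reaction at the primary allylic carbon (as for geranyl bromide) gives the allylic phosphonate with retention of the alkene geometry.

**Step 14**
Reactants: 22 diethyl [(2E)-6-(TBSO)-3-methylhex-2-en-1-yl]phosphonate; 15 (2E,4E,6E)-3,7-dimethyl-9-[(4R)-4-(TBSO)-2,6,6-trimethylcyclohex-1-en-1-yl]nona-2,4,6-trien-8-ynal
Product: 24 (4R)-4-(TBSO)-1-[(3E,5E,7E,9E,11E)-15-(TBSO)-3,7,12-trimethylpentadeca-3,5,7,9,11-pentaen-1-yn-1-yl]-2,6,6-trimethylcyclohex-1-ene, via potassium phosphonate carbanion 23 (not isolated)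
Conditions: KN(SiMe3)2, THF, −78 °C; then 15, −78 → 0 °C, dark
Reagents that add atoms: none
Why: Horner–Wadsworth–Emmons olefination with a semi-stabilised allylic phosphonate forms C15=C15' with E geometry; no carbanion is generated next to the 9E enyne, so that isomerisation-prone bond is left alone.

**Step 15**
Reactants: 24 (4R)-4-(TBSO)-1-[(3E,5E,7E,9E,11E)-15-(TBSO)-3,7,12-trimethylpentadeca-3,5,7,9,11-pentaen-1-yn-1-yl]-2,6,6-trimethylcyclohex-1-ene
Product: 25 (1R)-4-[(3E,5E,7E,9E,11E)-15-hydroxy-3,7,12-trimethylpentadeca-3,5,7,9,11-pentaen-1-yn-1-yl]-3,5,5-trimethylcyclohex-3-en-1-ol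
Conditions: Bu4NF, THF, 0 °C → rt, dark, argon
Reagents that add atoms: none
Why: Fluoride-mediated desilylation removes both silyl ethers under non-acidic conditions that leave the polyenyne geometry and the R carbinol centre unchanged.

**Compound list**
1 | (4R,6R)-4-hydroxy-2,2,6-trimethylcyclohexan-1-one (actinol) | O=C1[C@H](C)C[C@@H](O)CC1(C)C | starting material
2 | (4R,6R)-4-(TBSO)-2,2,6-trimethylcyclohexan-1-one | O=C1[C@H](C)C[C@@H](O[Si](C)(C)C(C)(C)C)CC1(C)C | intermediate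
3 | lithium (4R)-4-(TBSO)-2,6,6-trimethylcyclohex-1-en-1-olate | CC1=C(O[Li])C(C)(C)C[C@H](O[Si](C)(C)C(C)(C)C)C1 | intermediate
4 | (4R)-4-(TBSO)-2,6,6-trimethylcyclohex-1-en-1-yl trifluoromethanesulfonate | CC1=C(OS(=O)(=O)C(F)(F)F)C(C)(C)C[C@H](O[Si](C)(C)C(C)(C)C)C1 | intermediate
5 | (2E)-3-methylpent-2-en-4-yn-1-ol | C#C/C(C)=C/CO | starting material
6 | (2E)-5-[(4R)-4-(TBSO)-2,6,6-trimethylcyclohex-1-en-1-yl]-3-methylpent-2-en-4-yn-1-ol | CC1=C(C#C/C(C)=C/CO)C(C)(C)C[C@H](O[Si](C)(C)C(C)(C)C)C1 | intermediate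
7 | (2E)-5-[(4R)-4-(TBSO)-2,6,6-trimethylcyclohex-1-en-1-yl]-3-methylpent-2-en-4-ynal | CC1=C(C#C/C(C)=C/C=O)C(C)(C)C[C@H](O[Si](C)(C)C(C)(C)C)C1 | intermediate
8 | methyl 3-methylbut-2-enoate | COC(=O)C=C(C)C | starting material
9 | lithium 1-methoxy-3-methylbuta-1,3-dien-1-olate | COC(O[Li])=CC(C)=C | intermediate
10 | tert-butyl[(1-methoxy-3-methylbuta-1,3-dien-1-yl)oxy]dimethylsilane | COC(O[Si](C)(C)C(C)(C)C)=CC(C)=C | intermediate
11 | methyl (2E,6E)-5-hydroxy-3,7-dimethyl-9-[(4R)-4-(TBSO)-2,6,6-trimethylcyclohex-1-en-1-yl]nona-2,6-dien-8-ynoate (C5 epimers) | CC1=C(C#C/C(C)=C/C(O)C/C(C)=C/C(=O)OC)C(C)(C)C[C@H](O[Si](C)(C)C(C)(C)C)C1 | intermediate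
12 | 5-methanesulfonate of 11 | CC1=C(C#C/C(C)=C/C(OS(C)(=O)=O)C/C(C)=C/C(=O)OC)C(C)(C)C[C@H](O[Si](C)(C)C(C)(C)C)C1 | intermediate
13 | methyl (2E,4E,6E)-3,7-dimethyl-9-[(4R)-4-(TBSO)-2,6,6-trimethylcyclohex-1-en-1-yl]nona-2,4,6-trien-8-ynoate | CC1=C(C#C/C(C)=C/C=C/C(C)=C/C(=O)OC)C(C)(C)C[C@H](O[Si](C)(C)C(C)(C)C)C1 | intermediate
14 | (2E,4E,6E)-3,7-dimethyl-9-[(4R)-4-(TBSO)-2,6,6-trimethylcyclohex-1-en-1-yl]nona-2,4,6-trien-8-yn-1-ol | CC1=C(C#C/C(C)=C/C=C/C(C)=C/CO)C(C)(C)C[C@H](O[Si](C)(C)C(C)(C)C)C1 | intermediate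
15 | (2E,4E,6E)-3,7-dimethyl-9-[(4R)-4-(TBSO)-2,6,6-trimethylcyclohex-1-en-1-yl]nona-2,4,6-trien-8-ynal | CC1=C(C#C/C(C)=C/C=C/C(C)=C/C=O)C(C)(C)C[C@H](O[Si](C)(C)C(C)(C)C)C1 | intermediate
16 | pent-4-yn-1-ol | C#CCCCO | starting material
17 | tert-butyldimethyl(pent-4-yn-1-yloxy)silane | C#CCCCO[Si](C)(C)C(C)(C)C | intermediate
18 | [(1E)-5-(TBSO)-2-methylpent-1-en-1-yl]dimethylalumane | C[Al](C)/C=C(\C)CCCO[Si](C)(C)C(C)(C)C | intermediate
19 | lithium butyl[(1E)-5-(TBSO)-2-methylpent-1-en-1-yl]dimethylaluminate | [Li+].CCCC[Al-](C)(C)/C=C(\C)CCCO[Si](C)(C)C(C)(C)C | intermediate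
20 | (2E)-6-(TBSO)-3-methylhex-2-en-1-ol | OC/C=C(\C)CCCO[Si](C)(C)C(C)(C)C | intermediate
21 | tert-butyl{[(4E)-6-bromo-4-methylhex-4-en-1-yl]oxy}dimethylsilane | BrC/C=C(\C)CCCO[Si](C)(C)C(C)(C)C | intermediate
22 | diethyl [(2E)-6-(TBSO)-3-methylhex-2-en-1-yl]phosphonate | CCOP(=O)(OCC)C/C=C(\C)CCCO[Si](C)(C)C(C)(C)C | intermediate
23 | potassium salt of the C1 carbanion of 22 | [K+].CCOP(=O)(OCC)[CH-]/C=C(\C)CCCO[Si](C)(C)C(C)(C)C | intermediate
24 | (4R)-4-(TBSO)-1-[(3E,5E,7E,9E,11E)-15-(TBSO)-3,7,12-trimethylpentadeca-3,5,7,9,11-pentaen-1-yn-1-yl]-2,6,6-trimethylcyclohex-1-ene | CC1=C(C#C/C(C)=C/C=C/C(C)=C/C=C/C=C(\C)CCCO[Si](C)(C)C(C)(C)C)C(C)(C)C[C@H](O[Si](C)(C)C(C)(C)C)C1 | intermediate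
25 | (1R)-4-[(3E,5E,7E,9E,11E)-15-hydroxy-3,7,12-trimethylpentadeca-3,5,7,9,11-pentaen-1-yn-1-yl]-3,5,5-trimethylcyclohex-3-en-1-ol | CC1=C(C#C/C(C)=C/C=C/C(C)=C/C=C/C=C(\C)CCCO)C(C)(C)C[C@H](O)C1 | target

**Totals**
Total step count: 15. Longest linear sequence: 10 steps (1, 2, 3, 4, 6, 7, 8, 9, 14, 15, from compound 1).

**Steps most likely to fail**

Step 3 (Sonogashira coupling of a hindered, tetrasubstituted enol triflate; slow coupling or alkyne homocoupling). The fallback sets out from ketone 2 and alkynol 5 and comes back at compound 6. Alkynol 5 is treated with two equivalents of n-BuLi (THF, −78 → 0 °C) to give the dilithio acetylide–alkoxide F1, which is added to ketone 2. Aqueous work-up gives the tertiary propargylic diol F2. Its primary allylic hydroxyl is acetylated selectively (Ac2O, pyridine, 0 °C) to the monoacetate F3. The tertiary alcohol, whose only β-hydrogen is the ring C–H next to the methyl group, is dehydrated with POCl3/pyridine (80 °C) to the enyne acetate F4. Methanolysis (K2CO3, MeOH) returns 6.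

Step 6 (the vinylogous aldol; possible α- or 1,4-attack, or loss of 13E purity in the elimination of step 7). The fallback sets out from enynal 7 and comes back at compound 13, bypassing steps 5 to 7. A base-catalysed aldol condensation of 7 with acetone (acetone as solvent, dilute aq. NaOH, 0 °C → rt) gives the (11E)-dienynone F5. This is olefinated with the sodium salt of methyl (dimethoxyphosphoryl)acetate F6 (made with NaH in THF, 0 °C → rt). Ester 13 is obtained after chromatographic removal of the 13Z isomer.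

Step 14 (olefination of a sensitive polyenal; incomplete E-selectivity at C15=C15' or low conversion). The fallback sets out from aldehyde 15 and silyl ether 17 and comes back at compound 24. Takai iodo-olefination of 15 (CHI3, CrCl2, THF/dioxane, 0 °C) gives the (E)-tetraenynyl iodide F7. This is cross-coupled (Pd(PPh3)4, ZnCl2 as co-catalyst, THF, rt) with alkenylalane 18, generated from 17 as in step 11. The Negishi coupling forms the C15'–C14' bond with retention at both alkenes and gives 24.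

**Further compounds**
F1 | step 3 | lithium (2E)-5-lithio-3-methylpent-2-en-4-yn-1-olate | [Li]C#C/C(C)=C/CO[Li]
F2 | step 3 | (4R,6R)-4-(TBSO)-1-[(3E)-5-hydroxy-3-methylpent-3-en-1-yn-1-yl]-2,2,6-trimethylcyclohexan-1-ol (C1 not controlled) | OC1(C#C/C(C)=C/CO)[C@H](C)C[C@@H](O[Si](C)(C)C(C)(C)C)CC1(C)C
F3 | step 3 | (2E)-5-[(4R,6R)-4-(TBSO)-1-hydroxy-2,2,6-trimethylcyclohexyl]-3-methylpent-2-en-4-yn-1-yl acetate | OC1(C#C/C(C)=C/COC(C)=O)[C@H](C)C[C@@H](O[Si](C)(C)C(C)(C)C)CC1(C)C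
F4 | step 3 | (2E)-5-[(4R)-4-(TBSO)-2,6,6-trimethylcyclohex-1-en-1-yl]-3-methylpent-2-en-4-yn-1-yl acetate | CC1=C(C#C/C(C)=C/COC(C)=O)C(C)(C)C[C@H](O[Si](C)(C)C(C)(C)C)C1
F5 | step 6 | (3E,5E)-6-methyl-8-[(4R)-4-(TBSO)-2,6,6-trimethylcyclohex-1-en-1-yl]octa-3,5-dien-7-yn-2-one | CC1=C(C#C/C(C)=C/C=C/C(C)=O)C(C)(C)C[C@H](O[Si](C)(C)C(C)(C)C)C1
F6 | step 6 | sodium salt of methyl (dimethoxyphosphoryl)acetate | [Na+].COC(=O)[CH-]P(=O)(OC)OC
F7 | step 14 | (4R)-4-(TBSO)-1-[(3E,5E,7E,9E)-10-iodo-3,7-dimethyldeca-3,5,7,9-tetraen-1-yn-1-yl]-2,6,6-trimethylcyclohex-1-ene | CC1=C(C#C/C(C)=C/C=C/C(C)=C/C=C/I)C(C)(C)C[C@H](O[Si](C)(C)C(C)(C)C)C1
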